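The readings are calculated for substances that don't exist; scatter was added.

1. The decision is to reckon the blue run as one first-order fall of starting material, so that its target share at time t is F(1 − e^(−k_B t)). Here F is the share of charged starting material that ends as target, and k_B is the first-order constant of its consumption.

| flask | starting material | coupling partner | time |
|---|---|---|---|
| ochre | 300 mM | 900 mM |  |
| grey | 900 mM | 900 mM |  |
| green | 300 mM | 1800 mM |  |
| blue | 150 mM | 2700 mM | 22 min |

| run | time / min | [target] / mM |
|---|---|---|
| ochre run | 0.88 | 14.7 |
| ochre run | 1.5 | 22.3 |
| ochre run | 2.6 | 34.4 |
| ochre run | 4.4 | 59.7 |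
| ochre run | 7.5 | 90.4 |
| ochre run | 13 | 134.1 |
| ochre run | 22 | 175.4 |
| grey run | 0.88 | 26.3 |
| grey run | 1.5 | 42.4 |
| grey run | 2.6 | 70.5 |
| grey run | 4.4 | 112.1 |
| grey run | 7.5 | 175.4 |
| grey run | 13 | 254.8 |
| grey run | 22 | 344.6 |
| green run | 0.88 | 26.4 |
| green run | 1.5 | 41.2 |
| green run | 2.6 | 70.6 |
| green run | 4.4 | 107.4 |
| green run | 7.5 | 156.3 |
| green run | 13 | 202.6 |
| green run | 22 | 229.8 |

(each reading ± 0.9 mM)
- Overall: starting material + coupling partner -> target.
- Constant volume, constant temperature.
- A reading of a species includes what of it is bound.
- "The second partner" is coupling partner.
- An order is taken over about fifteen percent of the charge, up and down.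
- the exponent of [starting material] in the starting rate at the charge of the ochre run (at the point where two percent of the starting material have become target) (one fixed amount of target, the same in the runs compared)
- the exponent of [coupling partner] in the starting rate at the charge of the ochre run (at the point where two percent of the starting material have become target)
- target in the blue run at 22 min, as a share of the starting material charged

2. My reading of the orders uses target at 2.6 min: 34.4 mM in the ochre run, 70.5 mM in the grey run and 70.6 mM in the green run. These ratios give a mean order of 0.653 in starting material and 1.04 in coupling partner.

3. The blue run charges coupling partner at 18.0 to one, so coupling takes at most 5.56% of it. Starting material is the limiting reagent of the blue run. The first-order fall is an approximation: the mean order in starting material read above, between the ochre and grey charges, is 0.653, less than one.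

4. The green tail, each interval replaced by its mean rate, gives 8.42 mM min⁻¹, then 3.02 mM min⁻¹. The interval midpoints lie 7.25 min apart, so k_G = 0.141 min⁻¹. At order one in coupling partner, k_B = 0.212 min⁻¹.

5. Sensitivity: at 22 min the unturned share is 0.944%, and at half that constant it is 9.71%. An error in k_B is thus damped, whereas F passes one to one into the answer, so F has to be known well.

6. The green rate at 22 min is 1.60 mM min⁻¹, which leaves 11.3 mM still to come. So F = 80.4%, the ceiling share of charged starting material ending as target. My blue estimate is 79.6%.

7. The forecast gives 0.72, 1 and 87%, higher than my estimate, on the grounds “This looks like catalyst death or inhibition, worst at high partner and low starting material”.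

8. The simulation gives 0.65, 1.0 and 78.5%.

    starting material + coupling partner → target (0.1368 M⁻¹ min⁻¹)
    starting material + coupling partner → side product (0.03738 M⁻¹ min⁻¹)
    2 starting material ⇌ idle substrate dimer, settled at all times (5.540 M⁻¹)
    coupling partner → lost reagent (0.009120 min⁻¹)

In the blue run, charged with coupling partner at 18.0 to one, starting material turned by two parallel steps, and target took 78.5% of what turned, the selectivity, against F = 80.4%; the run reached 78.5%. Joining to idle substrate dimer and loss of coupling partner made no difference to that figure. In the ochre run, target reached a quarter of the charge at 5.95 min and half at 16.0 min, a ratio of 2.69, where a first-order fall with ceiling F gives 2.61.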